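Ring carbons are numbered C1 (quaternary oxirane carbon), C2 (CHOH), C3 (CHOBz), C4=C5 and C6 (oxirane CH); C7 is the exocyclic CH2. Everything rests on cutting C7–C1 one oxidation level below the oxirane, where C1 is the sp2 terminus of a C1=C6–C5=C4 diene. A Stille hydroxymethylation joins (tributylstannyl)methanol to the C1–Br bond of a bis-silylated bromocyclohexadiene-cis-diol, bought with C2 already correct. This one operation completes the carbon skeleton and plants on C1 the free CH2OH that then steers oxygen to C1=C6 only, anti to the C2 silyloxy group, setting C1 and C6 together. Mitsunobu inversion at C3 with benzoic acid ends the route.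

Key step: step 2

Remark: compound 1 is taken as purchasable. It is the enantiopure whole-cell dioxygenase metabolite of bromobenzene, sold as a buffer suspension, and is extracted into ethyl acetate before use.

Step 1
Reactants: 1 (1S,2S)-3-bromocyclohexa-3,5-diene-1,2-diol
Product: 2 (5S,6S)-1-bromo-5,6-bis(triethylsilyloxy)cyclohexa-1,3-diene
Conditions: TESCl, imidazole, DMAP (cat.), DMF, 0 °C to rt
Reagents that add atoms: chlorotriethylsilane CC[Si](Cl)(CC)CC
Why: Standard silyl ether formation under imidazole buffering, so no acid is present that could aromatise the dienediol; both stereocentres are untouched and both oxygens stay on the same (lower) ring face.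

Step 2
Reactants: 2 (5S,6S)-1-bromo-5,6-bis(triethylsilyloxy)cyclohexa-1,3-diene; 3 (tributylstannyl)methanol
Product: 4 [(5S,6R)-5,6-bis(triethylsilyloxy)cyclohexa-1,3-dien-1-yl]methanol
Conditions: Pd(PPh3)4 (10 mol %), degassed toluene, 80 °C
Reagents that add atoms: none
Why: Zerovalent palladium inserts into the C1–Br bond of the 1-bromo-1,3-diene, stannane 3 transfers its hydroxymethyl carbon C7 to palladium, and reductive elimination forges C7–C1 and returns the catalyst. The closest known reaction type is this one itself, the Stille (Kosugi–Migita) hydroxymethylation of aryl and alkenyl halides and triflates with (tributylstannyl)methanol; Stille couplings of protected halocyclohexadiene-cis-diols are also established. No ring is closed and no stereocentre is created, and C2 and C3 are spectators because silyloxy groups neither ionise nor eliminate under neutral, base-free conditions. The step needs group selectivity (CH2OH rather than butyl transfer), which the alpha-oxygen of 3 secures by accelerating transmetalation of that carbon; it also needs the diene to outlive the heating, which the two bulky silyl ethers, dilution and exclusion of acid secure against Diels–Alder dimerisation and aromatisation. The structural pay-off is that C1 is the only ring carbon without hydrogen, and attaching C7 while C1 is still sp2 removes any facial problem at the future quaternary centre: oxygen, not carbon, is later delivered anti to the C2 substituent, which leaves C7 cis to the C2 oxygen as the target demands.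

Step 3
Reactants: 4 [(5S,6R)-5,6-bis(triethylsilyloxy)cyclohexa-1,3-dien-1-yl]methanol
Product: 6 [(1S,2S,3S,6S)-2,3-bis(triethylsilyloxy)-7-oxabicyclo[4.1.0]hept-4-en-1-yl]methyl benzoate, via epoxy alcohol 5 (not isolated)
Conditions: VO(acac)2 (5 mol %), t-BuOOH (decane), CH2Cl2, 0 °C; P(OMe)3 to destroy excess peroxide; then BzCl, Et3N, DMAP (cat.), 0 °C
Reagents that add atoms: tert-butyl hydroperoxide CC(C)(C)OO; benzoyl chloride O=C(Cl)c1ccccc1
Why: Hydroxyl-directed vanadium-catalysed epoxidation, in which the C7 alkoxide binds the metal peroxide and reaches only the allylic C1=C6 bond, the pseudoaxial C2 silyloxy group blocks the lower face so that oxygen arrives anti to both silyl ethers and sets C1 and C6 in one event, and the sensitive epoxy alcohol is esterified in the same flask (in situ derivatisation).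

Step 4
Reactants: 6 [(1S,2S,3S,6S)-2,3-bis(triethylsilyloxy)-7-oxabicyclo[4.1.0]hept-4-en-1-yl]methyl benzoate
Product: 7 [(1R,2S,3S,6S)-2,3-dihydroxy-7-oxabicyclo[4.1.0]hept-4-en-1-yl]methyl benzoate
Conditions: TBAF/AcOH (equimolar), THF, 0 °C to rt
Reagents that add atoms: none
Why: Fluoride-induced Si–O cleavage, with acetic acid keeping the medium near neutral so that Payne rearrangement through a C2 alkoxide, benzoyl migration and oxirane opening should all stay silent; no stereocentre is touched, and the C1 descriptor changes only because the priority order changes.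

Step 5
Reactants: 7 [(1R,2S,3S,6S)-2,3-dihydroxy-7-oxabicyclo[4.1.0]hept-4-en-1-yl]methyl benzoate
Product: 8 [(1R,2S,3R,6S)-3-(benzoyloxy)-2-hydroxy-7-oxabicyclo[4.1.0]hept-4-en-1-yl]methyl benzoate
Conditions: PPh3, DIAD, BzOH, toluene, 0 °C to rt
Reagents that add atoms: benzoic acid O=C(O)c1ccccc1
Why: Mitsunobu reaction, in which the less hindered allylic C3 hydroxyl is activated on phosphorus and displaced by benzoate in an SN2 process with inversion (3S to 3R, now trans to the C2 hydroxyl and cis to the oxirane), while the C2 hydroxyl next to quaternary C1 is too hindered to react.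

Compound list
1 | (1S,2S)-3-bromocyclohexa-3,5-diene-1,2-diol | BrC1=CC=C[C@H](O)[C@@H]1O | starting material
2 | (5S,6S)-1-bromo-5,6-bis(triethylsilyloxy)cyclohexa-1,3-diene | BrC1=CC=C[C@H](O[Si](CC)(CC)CC)[C@@H]1O[Si](CC)(CC)CC | intermediate
3 | (tributylstannyl)methanol | CCCC[Sn](CCCC)(CCCC)CO | starting material
4 | [(5S,6R)-5,6-bis(triethylsilyloxy)cyclohexa-1,3-dien-1-yl]methanol | OCC1=CC=C[C@H](O[Si](CC)(CC)CC)[C@@H]1O[Si](CC)(CC)CC | intermediate
5 | [(1S,2S,3S,6S)-2,3-bis(triethylsilyloxy)-7-oxabicyclo[4.1.0]hept-4-en-1-yl]methanol (oxirane anti to both silyloxy groups) | OC[C@]12O[C@H]1C=C[C@H](O[Si](CC)(CC)CC)[C@@H]2O[Si](CC)(CC)CC | intermediate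
6 | [(1S,2S,3S,6S)-2,3-bis(triethylsilyloxy)-7-oxabicyclo[4.1.0]hept-4-en-1-yl]methyl benzoate | O=C(OC[C@]12O[C@H]1C=C[C@H](O[Si](CC)(CC)CC)[C@@H]2O[Si](CC)(CC)CC)c1ccccc1 | intermediate
7 | [(1R,2S,3S,6S)-2,3-dihydroxy-7-oxabicyclo[4.1.0]hept-4-en-1-yl]methyl benzoate (cis-diol anti to the oxirane) | O=C(OC[C@]12O[C@H]1C=C[C@H](O)[C@@H]2O)c1ccccc1 | intermediate
8 | [(1R,2S,3R,6S)-3-(benzoyloxy)-2-hydroxy-7-oxabicyclo[4.1.0]hept-4-en-1-yl]methyl benzoate | O=C(OC[C@]12O[C@H]1C=C[C@@H](OC(=O)c1ccccc1)[C@@H]2O)c1ccccc1 | target

Total step count: 5. Longest linear sequence: 5 (1, 2, 4, 6, 7, 8).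

Steps most likely to fail

Step 2. The diene may be lost to Diels–Alder dimerisation or aromatisation during heating before the slow hydroxymethyl transfer is complete, or butyl transfer may compete. The fallback replaces cross-coupling by a low-temperature carbonyl addition that makes the same bond. Setting out from 2, bromine–lithium exchange (t-BuLi, Et2O, −78 °C) should give the dienyllithium F1. Quenching it with gaseous monomeric formaldehyde (cracked paraformaldehyde) comes back to the route at 4.

Step 5. Benzoate may attack in the SN2′ sense at C5, the activated allylic alcohol may eliminate, or site selectivity may erode through a cyclic phosphorane of the cis-diol. The fallback activates both diol oxygens at once instead of one hydroxyl. Setting out from 7, SOCl2/Et3N (CH2Cl2, 0 °C) should give the cyclic sulfite F4. Cesium benzoate in warm DMF should open it at the allylic C3 carbon with inversion. The remaining C2 sulfite half-ester hydrolyses on aqueous work-up, coming back to the route at 8.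

Step 3. The vinyl oxirane may be opened by the Lewis-acidic vanadium species, or facial control may be incomplete. The fallback replaces directed oxygen transfer by cycloaddition and deoxygenation. Setting out from 4, benzoylation (BzCl, pyridine) gives the dienylmethyl benzoate F2. Tetraphenylporphyrin-sensitised photooxygenation (O2, visible light, CH2Cl2, −40 °C) should add singlet oxygen across C1 and C4, anti to the silyloxy groups, to give the endoperoxide F3. P(OMe)3 should attack the less hindered peroxide oxygen on C4. The released C1 alkoxide then closes on C6 in an SN2′ sense as the phosphate leaves C4, coming back to the route at 6.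

Further compounds
F1 | step 2 | [(5S,6R)-5,6-bis(triethylsilyloxy)cyclohexa-1,3-dien-1-yl]lithium | [Li]C1=CC=C[C@H](O[Si](CC)(CC)CC)[C@@H]1O[Si](CC)(CC)CC
F2 | step 3 | [(5S,6R)-5,6-bis(triethylsilyloxy)cyclohexa-1,3-dien-1-yl]methyl benzoate | O=C(OCC1=CC=C[C@H](O[Si](CC)(CC)CC)[C@@H]1O[Si](CC)(CC)CC)c1ccccc1
F3 | step 3 | [(1R,4R,7S,8S)-7,8-bis(triethylsilyloxy)-2,3-dioxabicyclo[2.2.2]oct-5-en-1-yl]methyl benzoate (peroxide bridge anti to both silyloxy groups) | O=C(OC[C@]12OO[C@H](C=C1)[C@H](O[Si](CC)(CC)CC)[C@@H]2O[Si](CC)(CC)CC)c1ccccc1
F4 | step 5 | cyclic C2,C3-sulfite of diol 7 (configuration at sulfur not defined) | O=C(OC[C@]12O[C@H]1C=C[C@@H]3OS(=O)O[C@H]23)c1ccccc1
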